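**Retrosynthetic overview** (benzofuran numbering: O1, C2, C3, C3a, C4–C7, C7a; ring A = benzene ring of the benzofuran)

1. The target is the monomethyl ester of lithospermic acid. The last C–C bond made is C4–CH= of the acrylate arm, by carboxylate-directed C–H olefination of acid 14 with acrylate 18; the free C3 acid of the target is the directing group, and one acidolysis then unmasks all phenols.
2. Ring A of 14 is taken back one oxidation level to the 4,5,6,7-tetrahydro-7-ketone 9, so that its catechol edge O1–C7a–C7–OH becomes the enol ether and ketone of a cyclic 1,2-diketone.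
3. Key disconnection: O1–C2 and C3a–C3 are cut together, as an oxidative radical (3+2) annulation of cyclohexane-1,2-dione 8 with the N-cinnamoyl sultam 7 by Mn(OAc)3; it makes the furan ring and both of its stereocentres.
4. Enabling feature: C3a lies between C7a–O1 and C4–H, and C7a carries O1 next to the C7 oxygen. With C7 as a ketone, O1–C7a=C3a is the enol of the 1,2-diketone: C3a is its radical carbon and O1 its enol oxygen.
5. Order of ring formation: ring A is bought as the six-membered carbocycle, the furan ring is closed in step 4, and ring A is aromatised in step 5. The two catechol rings come with 1 and 15.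

Key step: step 4

Assumption: thermal additions to N-enoyl derivatives of (2R)-bornane-10,2-sultam take place on the Cα-re face, so the (2S)-sultam is taken to direct the radical to the Cα-si face of 7, which corresponds to (3S) in 9.

Step 1
Reactants: 1 3,4-dihydroxybenzaldehyde
Product: 2 2,2-dimethyl-1,3-benzodioxole-5-carbaldehyde
Conditions: 2,2-dimethoxypropane, TsOH·H2O (cat.), toluene, reflux, MeOH removed over 4 Å sieves
Reagents that add atoms: 2,2-dimethoxypropane, COC(C)(C)OC
Why: Acid-catalysed transketalisation of the catechol (acetonide formation) is driven by removal of methanol, and no stereocentre is formed.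

Step 2
Reactants: 2 2,2-dimethyl-1,3-benzodioxole-5-carbaldehyde
Product: 4 (2E)-3-(2,2-dimethyl-1,3-benzodioxol-5-yl)prop-2-enoic acid, via arylidenemalonic acid 3 (not isolated)
Conditions: malonic acid, pyridine, piperidine (cat.), 90 °C
Reagents that add atoms: malonic acid, OC(=O)CC(=O)O
Why: Knoevenagel–Doebner condensation followed by decarboxylation in pyridine should give the thermodynamically preferred E-cinnamic acid, and the acetonide is stable to the basic medium.

Step 3
Reactants: 4 (2E)-3-(2,2-dimethyl-1,3-benzodioxol-5-yl)prop-2-enoic acid; 5 (2S)-bornane-10,2-sultam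
Product: 7 N-[(2E)-3-(2,2-dimethyl-1,3-benzodioxol-5-yl)prop-2-enoyl]-(2S)-bornane-10,2-sultam, via acid chloride 6 (not isolated)
Conditions: 1-chloro-N,N,2-trimethylprop-1-en-1-amine, CH2Cl2, 0 °C to rt; then 5, Et3N, DMAP (cat.), 0 °C to rt
Reagents that add atoms: none
Why: N-Acylation of the sulfonamide nitrogen by an acid chloride made under neutral conditions, so that the acetonide never meets HCl; the stereocentres of the auxiliary are carried in unchanged.

Step 4
Reactants: 7 N-[(2E)-3-(2,2-dimethyl-1,3-benzodioxol-5-yl)prop-2-enoyl]-(2S)-bornane-10,2-sultam; 8 cyclohexane-1,2-dione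
Product: 9 (2S,3S)-2-(2,2-dimethyl-1,3-benzodioxol-5-yl)-3-{[(2S)-bornane-10,2-sultam-N-yl]carbonyl}-2,3,5,6-tetrahydro-1-benzofuran-7(4H)-one (trans)
Conditions: 8 (3 equiv), Mn(OAc)3·2H2O (in portions), KOAc, AcOH, 60 °C, N2
Reagents that add atoms: none
Why: Proposed new method: cyclohexane-1,2-dione is fully enolised (2-hydroxycyclohex-2-enone), and oxidation of its manganese enolate by Mn(OAc)3 should give the electrophilic α-keto radical at the enol carbon, which adds to Cα of 7 (C3a–C3 bond) and leaves a benzylic radical that a second equivalent of Mn(OAc)3 oxidises to the cation stabilised by the 3,4-dioxygenated aryl group; the enol oxygen captures this cation (O1–C2 bond) and loss of a proton gives the 2-alkoxy enone 9. The closest known reaction type is the oxidative (3+2) annulation of cyclic 1,3-diketones with N-cinnamoyl sultams by Mn(OAc)3, which gives trans-2-aryl-2,3-dihydrofuran-3-carboxamides, and the related dihydrofuran synthesis from simple ketones and aryl alkenes; new is only the 1,2-diketone as radical precursor. Only the furan ring closes, by 5-exo-trig attack of the enol oxygen on the aryl-stabilised C2 cation after the intermolecular radical addition, while ring A enters as the intact six-membered carbocycle. C3 is controlled by the auxiliary, which shields the Cα-re face of the s-cis N-enoyl sultam so that the radical enters on the Cα-si face and sets (3S), and C2 is controlled by C3, because closure places the aryl group anti to the C3 acyl group and sets the trans (2S) centre. The step needs attack at Cα and not at Cβ, which the electrophilic radical and the benzylic stabilisation secure, closure through the near enol oxygen and not through the C7 carbonyl, which would demand a bridgehead enol ether, and a product inert to the oxidant, which holds because 9 no longer has an enolisable 1,2-diketone. The minor diastereomer should be removable by crystallisation of the sultam derivative.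

Step 5
Reactants: 9 (2S,3S)-2-(2,2-dimethyl-1,3-benzodioxol-5-yl)-3-{[(2S)-bornane-10,2-sultam-N-yl]carbonyl}-2,3,5,6-tetrahydro-1-benzofuran-7(4H)-one
Product: 11 N-{[(2S,3S)-2-(2,2-dimethyl-1,3-benzodioxol-5-yl)-7-hydroxy-2,3-dihydro-1-benzofuran-3-yl]carbonyl}-(2S)-bornane-10,2-sultam, via dienone tautomer 10 (not isolated)
Conditions: Pd(O2CCF3)2 (5 mol%), 2-(dimethylamino)pyridine (10 mol%), TsOH·H2O (20 mol%), O2 (1 atm), DMSO, 80 °C
Reagents that add atoms: none
Why: Aerobic dehydrogenation of a cyclohexenone to a phenol by divalent palladium (palladium enolate at C6, β-hydride elimination, tautomerisation of the cross-conjugated dienone) should aromatise ring A, while the imide-type C3–H is not enolised toward palladium under these weakly acidic conditions and both stereocentres stay as set.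

Step 6
Reactants: 11 N-{[(2S,3S)-2-(2,2-dimethyl-1,3-benzodioxol-5-yl)-7-hydroxy-2,3-dihydro-1-benzofuran-3-yl]carbonyl}-(2S)-bornane-10,2-sultam
Product: 12 N-{[(2S,3S)-2-(2,2-dimethyl-1,3-benzodioxol-5-yl)-7-(methoxymethoxy)-2,3-dihydro-1-benzofuran-3-yl]carbonyl}-(2S)-bornane-10,2-sultam
Conditions: MOMCl, iPr2NEt, CH2Cl2, 0 °C to rt
Reagents that add atoms: chloromethyl methyl ether, COCCl
Why: O-Alkylation of the phenol (Williamson type) under an amine base too weak to epimerise C3 gives an acetal that survives the basic and oxidative steps ahead and falls off in the final acidolysis.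

Step 7
Reactants: 12 N-{[(2S,3S)-2-(2,2-dimethyl-1,3-benzodioxol-5-yl)-7-(methoxymethoxy)-2,3-dihydro-1-benzofuran-3-yl]carbonyl}-(2S)-bornane-10,2-sultam
Product: 14 (2S,3S)-2-(2,2-dimethyl-1,3-benzodioxol-5-yl)-7-(methoxymethoxy)-2,3-dihydro-1-benzofuran-3-carboxylic acid, via peroxy acid 13 (not isolated)
Conditions: LiOH·H2O, 30% H2O2, THF/H2O, 0 °C; then Na2SO3 (aq); then 1 M HCl to pH 3
Reagents that add atoms: hydrogen peroxide, OO
Why: Hydroperoxide cleavage of the N-acyl sultam at the exocyclic carbonyl, followed by sulfite reduction of the peroxy acid, should free the acid and return the auxiliary; the trans arrangement is the thermodynamic one, so C3 is not at risk at 0 °C.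

Step 8
Reactants: 15 sodium (2R)-3-(3,4-dihydroxyphenyl)-2-hydroxypropanoate
Product: 16 methyl (2R)-3-(3,4-dihydroxyphenyl)-2-hydroxypropanoate
Conditions: HCl in MeOH (1.25 M), rt
Reagents that add atoms: methanol, CO
Why: Fischer esterification of the chiral-pool hydroxy acid leaves the carbinol stereocentre untouched.

Step 9
Reactants: 16 methyl (2R)-3-(3,4-dihydroxyphenyl)-2-hydroxypropanoate
Product: 17 methyl (2R)-3-(2,2-dimethyl-1,3-benzodioxol-5-yl)-2-hydroxypropanoate
Conditions: 2,2-dimethoxypropane, TsOH·H2O (cat.), toluene, reflux, MeOH removed over 4 Å sieves; dilute aqueous AcOH work-up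
Reagents that add atoms: 2,2-dimethoxypropane, COC(C)(C)OC
Why: Acetonide formation on the electron-rich catechol; any mixed ketal on the secondary alcohol is hydrolysed in the work-up, and the stereocentre is not involved.

Step 10
Reactants: 17 methyl (2R)-3-(2,2-dimethyl-1,3-benzodioxol-5-yl)-2-hydroxypropanoate
Product: 18 methyl (2R)-2-(acryloyloxy)-3-(2,2-dimethyl-1,3-benzodioxol-5-yl)propanoate
Conditions: acryloyl chloride, Et3N, CH2Cl2, −20 to 0 °C
Reagents that add atoms: acryloyl chloride, C=CC(=O)Cl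
Why: O-Acylation of the secondary alcohol with an acid chloride at low temperature should avoid both polymerisation of the acrylate and racemisation of the α-acyloxy ester.

Step 11
Reactants: 14 (2S,3S)-2-(2,2-dimethyl-1,3-benzodioxol-5-yl)-7-(methoxymethoxy)-2,3-dihydro-1-benzofuran-3-carboxylic acid; 18 methyl (2R)-2-(acryloyloxy)-3-(2,2-dimethyl-1,3-benzodioxol-5-yl)propanoate
Product: 19 (2S,3S)-2-(2,2-dimethyl-1,3-benzodioxol-5-yl)-4-[(1E)-3-{[(2R)-3-(2,2-dimethyl-1,3-benzodioxol-5-yl)-1-methoxy-1-oxopropan-2-yl]oxy}-3-oxoprop-1-en-1-yl]-7-(methoxymethoxy)-2,3-dihydro-1-benzofuran-3-carboxylic acid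
Conditions: Pd(OAc)2 (5 mol%), N-acetyl-L-isoleucine (10 mol%), KHCO3 (2 equiv), O2 (1 atm), tert-amyl alcohol, 85 °C; cold 1 M HCl work-up
Reagents that add atoms: none
Why: Carboxylate-directed ortho C–H olefination (Fujiwara–Moritani type, divalent palladium with a mono-N-protected amino acid ligand) is established for 2-aryl-2,3-dihydrobenzofuran-3-carboxylic acids; C4–H is the only C–H ortho to the CH(CO2H) arm, β-hydride elimination gives the E-alkene, and no stereocentre is formed.

Step 12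
Reactants: 19 (2S,3S)-2-(2,2-dimethyl-1,3-benzodioxol-5-yl)-4-[(1E)-3-{[(2R)-3-(2,2-dimethyl-1,3-benzodioxol-5-yl)-1-methoxy-1-oxopropan-2-yl]oxy}-3-oxoprop-1-en-1-yl]-7-(methoxymethoxy)-2,3-dihydro-1-benzofuran-3-carboxylic acid
Product: 20 (2S,3S)-2-(3,4-dihydroxyphenyl)-4-[(1E)-3-{[(2R)-3-(3,4-dihydroxyphenyl)-1-methoxy-1-oxopropan-2-yl]oxy}-3-oxoprop-1-en-1-yl]-7-hydroxy-2,3-dihydro-1-benzofuran-3-carboxylic acid (the target)
Conditions: TFA/H2O (9:1), 0 °C to rt
Reagents that add atoms: none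
Why: Acidolysis of the two catechol acetonides and of the MOM acetal leaves the methyl ester, the acrylate ester and the carboxylic acid in place, and the trans-dihydrobenzofuran is the thermodynamic arrangement under acid.

**Compound list**

1 | 3,4-dihydroxybenzaldehyde | O=Cc1ccc(O)c(O)c1 | starting material
2 | 2,2-dimethyl-1,3-benzodioxole-5-carbaldehyde | O=Cc1ccc2OC(C)(C)Oc2c1 | intermediate
3 | [(2,2-dimethyl-1,3-benzodioxol-5-yl)methylidene]propanedioic acid | OC(=O)C(=Cc1ccc2OC(C)(C)Oc2c1)C(=O)O | intermediate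
4 | (2E)-3-(2,2-dimethyl-1,3-benzodioxol-5-yl)prop-2-enoic acid | OC(=O)/C=C/c1ccc2OC(C)(C)Oc2c1 | intermediate
5 | (2S)-bornane-10,2-sultam, the (1R,5S,7S) enantiomer of 2,10-camphorsultam | N1[C@H]2C[C@@H]3CC[C@@]2(CS1(=O)=O)C3(C)C | starting material
6 | (2E)-3-(2,2-dimethyl-1,3-benzodioxol-5-yl)prop-2-enoyl chloride | ClC(=O)/C=C/c1ccc2OC(C)(C)Oc2c1 | intermediate
7 | N-[(2E)-3-(2,2-dimethyl-1,3-benzodioxol-5-yl)prop-2-enoyl]-(2S)-bornane-10,2-sultam | O=C(/C=C/c1ccc2OC(C)(C)Oc2c1)N1[C@H]2C[C@@H]3CC[C@@]2(CS1(=O)=O)C3(C)C | intermediate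
8 | cyclohexane-1,2-dione | O=C1CCCCC1=O | starting material
9 | (2S,3S)-2-(2,2-dimethyl-1,3-benzodioxol-5-yl)-3-{[(2S)-bornane-10,2-sultam-N-yl]carbonyl}-2,3,5,6-tetrahydro-1-benzofuran-7(4H)-one | C1CCC(=O)C2=C1[C@H](C(=O)N3[C@H]4C[C@@H]5CC[C@@]4(CS3(=O)=O)C5(C)C)[C@@H](c6ccc7OC(C)(C)Oc7c6)O2 | intermediate
10 | (2S,3S)-2-(2,2-dimethyl-1,3-benzodioxol-5-yl)-3-{[(2S)-bornane-10,2-sultam-N-yl]carbonyl}-2,3-dihydro-1-benzofuran-7(4H)-one (keto tautomer of 11) | C1C=CC(=O)C2=C1[C@H](C(=O)N3[C@H]4C[C@@H]5CC[C@@]4(CS3(=O)=O)C5(C)C)[C@@H](c6ccc7OC(C)(C)Oc7c6)O2 | intermediate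
11 | N-{[(2S,3S)-2-(2,2-dimethyl-1,3-benzodioxol-5-yl)-7-hydroxy-2,3-dihydro-1-benzofuran-3-yl]carbonyl}-(2S)-bornane-10,2-sultam | c1ccc(O)c2c1[C@H](C(=O)N3[C@H]4C[C@@H]5CC[C@@]4(CS3(=O)=O)C5(C)C)[C@@H](c6ccc7OC(C)(C)Oc7c6)O2 | intermediate
12 | N-{[(2S,3S)-2-(2,2-dimethyl-1,3-benzodioxol-5-yl)-7-(methoxymethoxy)-2,3-dihydro-1-benzofuran-3-yl]carbonyl}-(2S)-bornane-10,2-sultam | c1ccc(OCOC)c2c1[C@H](C(=O)N3[C@H]4C[C@@H]5CC[C@@]4(CS3(=O)=O)C5(C)C)[C@@H](c6ccc7OC(C)(C)Oc7c6)O2 | intermediate
13 | (2S,3S)-2-(2,2-dimethyl-1,3-benzodioxol-5-yl)-7-(methoxymethoxy)-2,3-dihydro-1-benzofuran-3-carboperoxoic acid | c1ccc(OCOC)c2c1[C@H](C(=O)OO)[C@@H](c3ccc4OC(C)(C)Oc4c3)O2 | intermediate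
14 | (2S,3S)-2-(2,2-dimethyl-1,3-benzodioxol-5-yl)-7-(methoxymethoxy)-2,3-dihydro-1-benzofuran-3-carboxylic acid | c1ccc(OCOC)c2c1[C@H](C(=O)O)[C@@H](c3ccc4OC(C)(C)Oc4c3)O2 | intermediate
15 | sodium (2R)-3-(3,4-dihydroxyphenyl)-2-hydroxypropanoate | [Na+].[O-]C(=O)[C@@H](Cc1ccc(O)c(O)c1)O | starting material
16 | methyl (2R)-3-(3,4-dihydroxyphenyl)-2-hydroxypropanoate | COC(=O)[C@@H](Cc1ccc(O)c(O)c1)O | intermediate
17 | methyl (2R)-3-(2,2-dimethyl-1,3-benzodioxol-5-yl)-2-hydroxypropanoate | COC(=O)[C@@H](Cc1ccc2OC(C)(C)Oc2c1)O | intermediate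
18 | methyl (2R)-2-(acryloyloxy)-3-(2,2-dimethyl-1,3-benzodioxol-5-yl)propanoate | COC(=O)[C@@H](Cc1ccc2OC(C)(C)Oc2c1)OC(=O)C=C | intermediate
19 | (2S,3S)-2-(2,2-dimethyl-1,3-benzodioxol-5-yl)-4-[(1E)-3-{[(2R)-3-(2,2-dimethyl-1,3-benzodioxol-5-yl)-1-methoxy-1-oxopropan-2-yl]oxy}-3-oxoprop-1-en-1-yl]-7-(methoxymethoxy)-2,3-dihydro-1-benzofuran-3-carboxylic acid | COC(=O)[C@@H](Cc1ccc2OC(C)(C)Oc2c1)OC(=O)/C=C/c1ccc(OCOC)c2c1[C@H](C(=O)O)[C@@H](c1ccc3OC(C)(C)Oc3c1)O2 | intermediate
20 | (2S,3S)-2-(3,4-dihydroxyphenyl)-4-[(1E)-3-{[(2R)-3-(3,4-dihydroxyphenyl)-1-methoxy-1-oxopropan-2-yl]oxy}-3-oxoprop-1-en-1-yl]-7-hydroxy-2,3-dihydro-1-benzofuran-3-carboxylic acid | COC(=O)[C@@H](Cc1ccc(O)c(O)c1)OC(=O)/C=C/c1ccc(O)c2c1[C@H](C(=O)O)[C@@H](c1ccc(O)c(O)c1)O2 | target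

**Step count and risks**

Total step count: 12. Longest linear sequence: 9 steps (steps 1 to 7, then 11 and 12).

The three steps most likely to fail:

1. Step 4 (bears the label). The diketone-derived radical may couple with itself or be oxidised further before it adds to 7, or the auxiliary may discriminate the two alkene faces poorly. The fallback uses known chemistry, sets out from 7 and comes back to the route at 19. The precedented annulation of 7 with cyclohexane-1,3-dione and Mn(OAc)3·2H2O in AcOH should give the 4-oxo-tetrahydrobenzofuran F1. Aerobic dehydrogenation with Pd(O2CCF3)2 then gives the 4-hydroxy-2,3-dihydrobenzofuran F2. Potassium nitrosodisulfonate, (KSO3)2NO, oxidises its free para position to give the 4,7-quinone F3, and Na2S2O4 reduces this to the hydroquinone F4. One equivalent of MOMCl with iPr2NEt protects the unhindered 7-OH and gives the mono-MOM ether F5. LiOH/H2O2 removes the sultam to give the hydroxy acid F6, and PhNTf2/Et3N converts the 4-OH into the aryl triflate F7. A Heck reaction of F7 with 18 (Pd(OAc)2, 1,3-bis(diphenylphosphino)propane, Et3N, DMF, 80 °C) gives 19. In this variant ring A comes from a 1,3-diketone, its C4 carbonyl serves as the handle for the acrylate arm, and the C7 oxygen is added by para-oxidation.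

2. Step 5. The aerobic conditions may dehydrogenate across C2–C3 to the benzofuran, which would erase both stereocentres, or the acid co-catalyst may cleave the acetonide. The fallback sets out from 9 and comes back at 11. It replaces the catalytic dehydrogenation by a stoichiometric selenoxide route that needs neither base nor a metal. α-Selenenylation of the ketone through its enol with PhSeCl in EtOAc gives the 6-(phenylselanyl) ketone F8. H2O2/pyridine in CH2Cl2 oxidises it to the selenoxide, whose syn-elimination gives dienone 10 and, by tautomerisation, 11.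

3. Step 12. In the single acidolysis, the cations set free from the MOM group may alkylate the liberated catechols, and the benzylic C2–O1 bond may ionise under prolonged acid. The fallback sets out from 19 and comes back at 20, and unmasks in two stages. ZnBr2 with 1-propanethiol in CH2Cl2 removes only the MOM group, the thiol trapping the methoxymethyl cation, and gives the phenol bis-acetonide F9. A short treatment with TFA/H2O then cleaves the two acetonides, which release only acetone, and gives 20.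

**Further compounds**

F1 | step 4 | (2S,3S)-2-(2,2-dimethyl-1,3-benzodioxol-5-yl)-3-{[(2S)-bornane-10,2-sultam-N-yl]carbonyl}-3,5,6,7-tetrahydro-1-benzofuran-4(2H)-one | O=C1CCCC2=C1[C@H](C(=O)N3[C@H]4C[C@@H]5CC[C@@]4(CS3(=O)=O)C5(C)C)[C@@H](c6ccc7OC(C)(C)Oc7c6)O2
F2 | step 4 | N-{[(2S,3S)-2-(2,2-dimethyl-1,3-benzodioxol-5-yl)-4-hydroxy-2,3-dihydro-1-benzofuran-3-yl]carbonyl}-(2S)-bornane-10,2-sultam | Oc1cccc2c1[C@H](C(=O)N3[C@H]4C[C@@H]5CC[C@@]4(CS3(=O)=O)C5(C)C)[C@@H](c6ccc7OC(C)(C)Oc7c6)O2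
F3 | step 4 | (2S,3S)-2-(2,2-dimethyl-1,3-benzodioxol-5-yl)-3-{[(2S)-bornane-10,2-sultam-N-yl]carbonyl}-2,3-dihydro-1-benzofuran-4,7-dione | O=C1C=CC(=O)C2=C1[C@H](C(=O)N3[C@H]4C[C@@H]5CC[C@@]4(CS3(=O)=O)C5(C)C)[C@@H](c6ccc7OC(C)(C)Oc7c6)O2
F4 | step 4 | N-{[(2S,3S)-2-(2,2-dimethyl-1,3-benzodioxol-5-yl)-4,7-dihydroxy-2,3-dihydro-1-benzofuran-3-yl]carbonyl}-(2S)-bornane-10,2-sultam | Oc1ccc(O)c2c1[C@H](C(=O)N3[C@H]4C[C@@H]5CC[C@@]4(CS3(=O)=O)C5(C)C)[C@@H](c6ccc7OC(C)(C)Oc7c6)O2
F5 | step 4 | N-{[(2S,3S)-2-(2,2-dimethyl-1,3-benzodioxol-5-yl)-4-hydroxy-7-(methoxymethoxy)-2,3-dihydro-1-benzofuran-3-yl]carbonyl}-(2S)-bornane-10,2-sultam | Oc1ccc(OCOC)c2c1[C@H](C(=O)N3[C@H]4C[C@@H]5CC[C@@]4(CS3(=O)=O)C5(C)C)[C@@H](c6ccc7OC(C)(C)Oc7c6)O2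
F6 | step 4 | (2S,3S)-2-(2,2-dimethyl-1,3-benzodioxol-5-yl)-4-hydroxy-7-(methoxymethoxy)-2,3-dihydro-1-benzofuran-3-carboxylic acid | Oc1ccc(OCOC)c2c1[C@H](C(=O)O)[C@@H](c3ccc4OC(C)(C)Oc4c3)O2
F7 | step 4 | (2S,3S)-2-(2,2-dimethyl-1,3-benzodioxol-5-yl)-7-(methoxymethoxy)-4-{[(trifluoromethyl)sulfonyl]oxy}-2,3-dihydro-1-benzofuran-3-carboxylic acid | FC(F)(F)S(=O)(=O)Oc1ccc(OCOC)c2c1[C@H](C(=O)O)[C@@H](c3ccc4OC(C)(C)Oc4c3)O2
F8 | step 5 | (2S,3S)-2-(2,2-dimethyl-1,3-benzodioxol-5-yl)-3-{[(2S)-bornane-10,2-sultam-N-yl]carbonyl}-6-(phenylselanyl)-2,3,5,6-tetrahydro-1-benzofuran-7(4H)-one (mixture at C6) | C1CC([Se]c8ccccc8)C(=O)C2=C1[C@H](C(=O)N3[C@H]4C[C@@H]5CC[C@@]4(CS3(=O)=O)C5(C)C)[C@@H](c6ccc7OC(C)(C)Oc7c6)O2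
F9 | step 12 | (2S,3S)-2-(2,2-dimethyl-1,3-benzodioxol-5-yl)-4-[(1E)-3-{[(2R)-3-(2,2-dimethyl-1,3-benzodioxol-5-yl)-1-methoxy-1-oxopropan-2-yl]oxy}-3-oxoprop-1-en-1-yl]-7-hydroxy-2,3-dihydro-1-benzofuran-3-carboxylic acid | COC(=O)[C@@H](Cc1ccc2OC(C)(C)Oc2c1)OC(=O)/C=C/c1ccc(O)c2c1[C@H](C(=O)O)[C@@H](c1ccc3OC(C)(C)Oc3c1)O2
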